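**Plan**
Locants: acyl chain C1 (C=O) to C16, benzene ring C1' (acylated carbon) to C6'. Retrosynthesis: after removal of the O-alkyl and O-silyl groups, the ring is cut at C1'–C6' and C2'–C3', then the chain at C1–C1' and at C11–C12.
Enabling feature: the ring carries oxygen on C2', C4' and C6' and the C1 carbonyl on C1'. C3'–C4'–C5'–C6' with O4' and O6' are a 1,1,3-trioxygenated butadiene; C1'–C2' with O2' and the C1 carbonyl are a 3-alkoxy ynone.
Forward: C11–C12 is joined first (Grignard reagent plus epoxide), the chain end is oxidised to C1 and extended by the two alkyne carbons (C1–C1'). The only ring is then built by cycloaddition and aromatisation, and one dealkylation/desilylation step finishes.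
Stereochemistry: the single stereocentre, C13 (S), is bought with (S)-1,2-epoxypentane and is never a reaction site.

Key step: step 8

Remark: (S)-1,2-epoxypentane is taken as a purchasable single enantiomer; attack at its CH2 carbon leaves the descriptor (S), because the long chain outranks propyl just as the oxirane CH2 does.

**Route**

Step 1
Reactants: 1 11-bromoundec-1-ene; 2 (S)-1,2-epoxypentane
Product: 4 (4S)-hexadec-15-en-4-ol, via undec-10-enylmagnesium bromide 3 (not isolated)
Conditions: Mg, THF, rt; then 2, CuI (10 mol%), THF, −30 → 0 °C; sat. aq. NH4Cl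
Reagents that add atoms: none
Why: Copper-catalysed Grignard opening of a terminal epoxide is an SN2 attack at the unsubstituted CH2 carbon, so the stereocentre of 2 is not involved and becomes C13 with (S) configuration, while the terminal alkene is inert.

Step 2
Reactants: 4 (4S)-hexadec-15-en-4-ol
Product: 5 tert-butyl{[(4S)-hexadec-15-en-4-yl]oxy}dimethylsilane
Conditions: TBSCl, imidazole, DMF, rt
Reagents that add atoms: tert-butyldimethylsilyl chloride, CC(C)(C)[Si](C)(C)Cl
Why: Imidazole-promoted silylation of a secondary alcohol is routine, and the resulting silyl ether should withstand the borane, oxidant, organolithium and dilute-acid conditions that follow.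

Step 3
Reactants: 5 tert-butyl{[(4S)-hexadec-15-en-4-yl]oxy}dimethylsilane
Product: 7 (13S)-13-[(tert-butyldimethylsilyl)oxy]hexadecan-1-ol, via B-alkyl-9-borabicyclo[3.3.1]nonane 6 (not isolated)
Conditions: 9-BBN (0.5 M in THF), 0 °C → rt; then NaOH (aq.), H2O2 (30%), 0 °C → rt
Reagents that add atoms: hydrogen peroxide, OO
Why: Hydroboration–oxidation with a bulky dialkylborane places boron on the terminal carbon (anti-Markovnikov) and alkaline peroxide replaces it by hydroxyl, which should give the primary alcohol with the silyl ether untouched.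

Step 4
Reactants: 7 (13S)-13-[(tert-butyldimethylsilyl)oxy]hexadecan-1-ol
Product: 9 (13S)-13-[(tert-butyldimethylsilyl)oxy]hexadecanoic acid, via hexadecanal 8 (not isolated)
Conditions: TEMPO (20 mol%), PhI(OAc)2 (2.2 equiv), MeCN–CH2Cl2–H2O, rt
Reagents that add atoms: water, O
Why: In this nitroxyl-catalysed oxidation the oxoammonium ion takes the primary alcohol to the aldehyde, whose hydrate is oxidised on to the acid in the aqueous medium, and a secondary silyl ether tolerates the weakly acidic mixture.

Step 5
Reactants: 9 (13S)-13-[(tert-butyldimethylsilyl)oxy]hexadecanoic acid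
Product: 11 (13S)-13-[(tert-butyldimethylsilyl)oxy]-N-methoxy-N-methylhexadecanamide, via acyl imidazole 10 (not isolated)
Conditions: 1,1'-carbonyldiimidazole (CDI), CH2Cl2, rt; then MeNH(OMe)·HCl, rt
Reagents that add atoms: N,O-dimethylhydroxylamine hydrochloride, CNOC.Cl
Why: Amide formation by CDI activation proceeds through the acyl imidazole, which the amine freed from its hydrochloride by the released imidazole acylates cleanly under conditions that do not affect the silyl ether.

Step 6
Reactants: 11 (13S)-13-[(tert-butyldimethylsilyl)oxy]-N-methoxy-N-methylhexadecanamide; 12 ethoxyacetylene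
Product: 15 (15S)-15-[(tert-butyldimethylsilyl)oxy]-1-ethoxyoctadec-1-yn-3-one, via lithium ethoxyacetylide 13 (not isolated), via tetrahedral lithium adduct 14 (not isolated)
Conditions: 12 (2.0 equiv), n-BuLi (1.8 equiv), THF, −78 °C; then 11, −78 → −30 °C; inverse quench into cold sat. aq. NH4Cl/Et2O; rapid filtration through Et3N-deactivated SiO2
Reagents that add atoms: none
Why: In this Weinreb ketone synthesis the acetylide adds once to give the N,O-chelated adduct 14, which collapses to the ketone only on the cold quench, so over-addition is excluded and the acid-sensitive ynol ether never meets more than a near-neutral aqueous phase.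

Step 7
Reactants: 16 methyl (E)-3-methoxybut-2-enoate
Product: 18 1,3-dimethoxy-1-(trimethylsilyloxy)buta-1,3-diene, via lithium dienolate 17 (not isolated)
Conditions: LDA (1.1 equiv), THF, −78 °C; then Me3SiCl, −78 °C → rt; filtration under Ar, distillation
Reagents that add atoms: chlorotrimethylsilane, C[Si](C)(C)Cl
Why: Deprotonation of the C4 methyl group of the vinylogous ester gives the extended dienolate, which the hard silyl chloride traps on oxygen to form the silyl ketene acetal; its geometry is immaterial because that carbon becomes an arene carbon.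

Step 8
Reactants: 15 (15S)-15-[(tert-butyldimethylsilyl)oxy]-1-ethoxyoctadec-1-yn-3-one; 18 1,3-dimethoxy-1-(trimethylsilyloxy)buta-1,3-diene
Product: 21 (13S)-13-[(tert-butyldimethylsilyl)oxy]-1-(2-ethoxy-6-hydroxy-4-methoxyphenyl)hexadecan-1-one, via cyclohexa-1,4-diene cycloadduct 19 (not isolated), via aryl trimethylsilyl ether 20 (not isolated)
Conditions: 18 (2.5 equiv), PhMe (1 M), Ar, 23 → 60 °C; then 0.1 M HCl (aq.)–THF, 0 °C
Reagents that add atoms: none
Why: Proposed new method: the diene is a vinylogous silyl ketene acetal with its largest HOMO coefficient on the CH2 terminus, and the ynone, although tempered by the ethoxy donor, keeps its LUMO centred on the ethoxy-bearing β-carbon, so bonding should begin between these two atoms (C2'–C3') and be completed between the ketene acetal carbon and the α-carbon (C1'–C6'), either in one asynchronous [4+2] event or as a Mukaiyama–Michael addition whose allenolate then attacks the silyloxycarbenium carbon, both paths ending in cyclohexa-1,4-diene 19. The closest known reaction type is the Diels–Alder addition of 1,1,3-trioxygenated butadienes to acetylenic ketones and esters followed by loss of alcohol, which gives resorcinol derivatives; new here is the oxygen substituent on the alkyne carbon that becomes C2'. The benzene ring is closed by intermolecular union of a four-carbon and a two-carbon unit, the second bond of a stepwise course being a 6-exo-trig closure, and it becomes aromatic when dilute acid ionises the mixed methyl silyl ketal of 19, the ring CH2 loses a proton and methanol departs; the same acid hydrolyses aryl silyl ether 20. No lasting stereocentre is formed, since the ketal carbon of 19 is stereogenic only until aromatisation and C13 is a remote spectator under its silyl ether. The step needs regioselectivity, which the matched polarisation of the partners should secure (the reverse orientation would join the nucleophilic diene terminus to the electron-rich α-carbon), and chemoselectivity for C≡C over C=O, which the absence of a Lewis acid favours; the temperature is held at or below 60 °C so that the ethyl ynol ether does not lose ethene.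

Step 9
Reactants: 21 (13S)-13-[(tert-butyldimethylsilyl)oxy]-1-(2-ethoxy-6-hydroxy-4-methoxyphenyl)hexadecan-1-one
Product: 23 (13S)-13-hydroxy-1-(2,4,6-trihydroxyphenyl)hexadecan-1-one, via per-O-dibromoboryl ester 22 (not isolated)
Conditions: BBr3 (1 M in CH2Cl2, 6 equiv), CH2Cl2, −78 → 0 °C; then MeOH, 0 °C → rt
Reagents that add atoms: none
Why: In this Lewis-acid ether cleavage boron binds each ether oxygen, bromide removes methyl and ethyl by SN2 and the silyl group by attack at silicon (the C1 ketone assisting at the ortho oxygen by chelation), and methanolysis of the boron esters, with the HBr it generates removing any silyl ether left, should release the triphenol and the C13 alcohol, whose C–O bond is not broken at this temperature, so (S) is retained.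

**Compound list**
1 | 11-bromoundec-1-ene | C=CCCCCCCCCCBr | starting material
2 | (S)-1,2-epoxypentane [(2S)-2-propyloxirane] | CCC[C@H]1CO1 | starting material
3 | undec-10-enylmagnesium bromide | C=CCCCCCCCCC[Mg]Br | intermediate
4 | (4S)-hexadec-15-en-4-ol | CCC[C@H](O)CCCCCCCCCCC=C | intermediate
5 | tert-butyl{[(4S)-hexadec-15-en-4-yl]oxy}dimethylsilane | CCC[C@H](O[Si](C)(C)C(C)(C)C)CCCCCCCCCCC=C | intermediate
6 | 9-{(13S)-13-[(tert-butyldimethylsilyl)oxy]hexadecyl}-9-borabicyclo[3.3.1]nonane | CCC[C@H](O[Si](C)(C)C(C)(C)C)CCCCCCCCCCCCB1C2CCCC1CCC2 | intermediate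
7 | (13S)-13-[(tert-butyldimethylsilyl)oxy]hexadecan-1-ol | CCC[C@H](O[Si](C)(C)C(C)(C)C)CCCCCCCCCCCCO | intermediate
8 | (13S)-13-[(tert-butyldimethylsilyl)oxy]hexadecanal | CCC[C@H](O[Si](C)(C)C(C)(C)C)CCCCCCCCCCCC=O | intermediate
9 | (13S)-13-[(tert-butyldimethylsilyl)oxy]hexadecanoic acid | CCC[C@H](O[Si](C)(C)C(C)(C)C)CCCCCCCCCCCC(=O)O | intermediate
10 | (13S)-13-[(tert-butyldimethylsilyl)oxy]-1-(1H-imidazol-1-yl)hexadecan-1-one | CCC[C@H](O[Si](C)(C)C(C)(C)C)CCCCCCCCCCCC(=O)n1ccnc1 | intermediate
11 | (13S)-13-[(tert-butyldimethylsilyl)oxy]-N-methoxy-N-methylhexadecanamide | CCC[C@H](O[Si](C)(C)C(C)(C)C)CCCCCCCCCCCC(=O)N(C)OC | intermediate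
12 | ethoxyacetylene (ethoxyethyne) | CCOC#C | starting material
13 | lithium ethoxyacetylide | CCOC#C[Li] | intermediate
14 | lithium (15S)-15-[(tert-butyldimethylsilyl)oxy]-1-ethoxy-3-[methoxy(methyl)amino]octadec-1-yn-3-olate (both C3 epimers) | CCC[C@H](O[Si](C)(C)C(C)(C)C)CCCCCCCCCCCC(O[Li])(C#COCC)N(C)OC | intermediate
15 | (15S)-15-[(tert-butyldimethylsilyl)oxy]-1-ethoxyoctadec-1-yn-3-one | CCC[C@H](O[Si](C)(C)C(C)(C)C)CCCCCCCCCCCC(=O)C#COCC | intermediate
16 | methyl (E)-3-methoxybut-2-enoate | CO/C(C)=C/C(=O)OC | starting material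
17 | lithium 1,3-dimethoxybuta-1,3-dien-1-olate | C=C(OC)C=C(OC)O[Li] | intermediate
18 | 1,3-dimethoxy-1-(trimethylsilyloxy)buta-1,3-diene | C=C(OC)C=C(OC)O[Si](C)(C)C | intermediate
19 | (13S)-13-[(tert-butyldimethylsilyl)oxy]-1-[2-ethoxy-4,6-dimethoxy-6-(trimethylsilyloxy)cyclohexa-1,4-dien-1-yl]hexadecan-1-one (both epimers at the ketal carbon) | CCC[C@H](O[Si](C)(C)C(C)(C)C)CCCCCCCCCCCC(=O)C1=C(OCC)CC(OC)=CC1(OC)O[Si](C)(C)C | intermediate
20 | (13S)-13-[(tert-butyldimethylsilyl)oxy]-1-[2-ethoxy-4-methoxy-6-(trimethylsilyloxy)phenyl]hexadecan-1-one | CCC[C@H](O[Si](C)(C)C(C)(C)C)CCCCCCCCCCCC(=O)c1c(OCC)cc(OC)cc1O[Si](C)(C)C | intermediate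
21 | (13S)-13-[(tert-butyldimethylsilyl)oxy]-1-(2-ethoxy-6-hydroxy-4-methoxyphenyl)hexadecan-1-one | CCC[C@H](O[Si](C)(C)C(C)(C)C)CCCCCCCCCCCC(=O)c1c(O)cc(OC)cc1OCC | intermediate
22 | (13S)-13-(dibromoboryloxy)-1-[2,4,6-tris(dibromoboryloxy)phenyl]hexadecan-1-one (representative boron-bound form) | CCC[C@H](OB(Br)Br)CCCCCCCCCCCC(=O)c1c(OB(Br)Br)cc(OB(Br)Br)cc1OB(Br)Br | intermediate
23 | (13S)-13-hydroxy-1-(2,4,6-trihydroxyphenyl)hexadecan-1-one | CCC[C@H](O)CCCCCCCCCCCC(=O)c1c(O)cc(O)cc1O | target

**Count**
Total: 9 steps. Longest linear sequence: 8 steps (steps 1–6, 8 and 9); step 7 is a one-step branch.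

**Steps most likely to fail**

Step 8 (the step marked as a proposed new method). The ethoxy donor may make the alkyne too slow a 2π partner. Loss of ethene from the ynol ether, hydrolysis of the diene, or expulsion of ethoxide from an open-chain Michael adduct could then outrun ring closure. The fallback uses known chemistry, gives up the benzannulation, sets out from amide 11 and returns at target 23. Phloroglucinol is converted with MOMCl and iPr2NEt in CH2Cl2 into 1,3,5-tris(methoxymethoxy)benzene F1. F1 is lithiated between two acetal oxygens (n-BuLi, THF, 0 °C) to 2,4,6-tris(methoxymethoxy)phenyllithium F2. Addition of F2 to 11 (Weinreb ketone synthesis, −78 → 0 °C) should give (13S)-13-[(tert-butyldimethylsilyl)oxy]-1-[2,4,6-tris(methoxymethoxy)phenyl]hexadecan-1-one F3. Methanolic HCl then removes the three acetals and the silyl ether in one operation to give 23.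

Step 6. The ynol ether may be hydrated, or the liberated N,O-dimethylhydroxylamine may add to the ynone, while the tetrahedral adduct collapses during the quench. The fallback changes the oxidation level at which the alkyne is introduced, sets out from alcohol 7 and returns at ynone 15. Alcohol 7 is oxidised only as far as aldehyde 8, now isolated (SO3·pyridine, DMSO, iPr2NEt; Parikh–Doering oxidation). Aldehyde 8 is treated with lithium ethoxyacetylide 13 at −78 °C to give (15S)-15-[(tert-butyldimethylsilyl)oxy]-1-ethoxyoctadec-1-yn-3-ol F4 as both C3 epimers. Oxidation of the propargylic alcohol with activated MnO2 in CH2Cl2 should then give 15 under neutral conditions, with no amine set free.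

Step 9. Substitution or elimination may occur at C13 through its boron ester while the para methyl ether is still being cleaved. The fallback changes the protection of C13, sets out from 21 and returns at 23. The silyl ether is removed with TBAF in THF to give (13S)-1-(2-ethoxy-6-hydroxy-4-methoxyphenyl)-13-hydroxyhexadecan-1-one F5. Ac2O, pyridine and DMAP convert F5 into (4S)-16-[2-(acetyloxy)-6-ethoxy-4-methoxyphenyl]-16-oxohexadecan-4-yl acetate F6, so that no alkyl borate can form at C13. BBr3 (CH2Cl2, −78 → 0 °C, methanol quench) then cleaves the two aryl ethers and the aryl acetate to give, chiefly, (4S)-16-oxo-16-(2,4,6-trihydroxyphenyl)hexadecan-4-yl acetate F7. Methanolysis of F7 (K2CO3, degassed MeOH, rt) gives 23.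

**Further compounds**
F1 | step 8 | 1,3,5-tris(methoxymethoxy)benzene | COCOc1cc(OCOC)cc(OCOC)c1
F2 | step 8 | 2,4,6-tris(methoxymethoxy)phenyllithium | [Li]c1c(OCOC)cc(OCOC)cc1OCOC
F3 | step 8 | (13S)-13-[(tert-butyldimethylsilyl)oxy]-1-[2,4,6-tris(methoxymethoxy)phenyl]hexadecan-1-one | CCC[C@H](O[Si](C)(C)C(C)(C)C)CCCCCCCCCCCC(=O)c1c(OCOC)cc(OCOC)cc1OCOC
F4 | step 6 | (15S)-15-[(tert-butyldimethylsilyl)oxy]-1-ethoxyoctadec-1-yn-3-ol | CCC[C@H](O[Si](C)(C)C(C)(C)C)CCCCCCCCCCCC(O)C#COCC
F5 | step 9 | (13S)-1-(2-ethoxy-6-hydroxy-4-methoxyphenyl)-13-hydroxyhexadecan-1-one | CCC[C@H](O)CCCCCCCCCCCC(=O)c1c(O)cc(OC)cc1OCC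
F6 | step 9 | (4S)-16-[2-(acetyloxy)-6-ethoxy-4-methoxyphenyl]-16-oxohexadecan-4-yl acetate | CCC[C@H](OC(C)=O)CCCCCCCCCCCC(=O)c1c(OC(C)=O)cc(OC)cc1OCC
F7 | step 9 | (4S)-16-oxo-16-(2,4,6-trihydroxyphenyl)hexadecan-4-yl acetate | CCC[C@H](OC(C)=O)CCCCCCCCCCCC(=O)c1c(O)cc(O)cc1O
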